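All constants are assumed, and the outcome is calculated.

To whoever takes the bench next: these flasks of Q and D are yours, with these equations, settings and questions.

    Q.D → L (k1 = 3.11 × 10⁻⁴ min⁻¹, Ea1 = 111 kJ mol⁻¹)
    D → E (k2 = 1.34 × 10⁻⁶ min⁻¹, Ea2 = 113 kJ mol⁻¹)
    Q + D → Q.D (k3 = 0.00747 M⁻¹ min⁻¹, Ea3 = 83.0 kJ mol⁻¹)
    Q → G (k4 = 0.00337 min⁻¹, Ea4 = 102 kJ mol⁻¹)
    2 Q → Q2 (k5 = 0.00247 M⁻¹ min⁻¹, Ea5 = 71.0 kJ mol⁻¹)
    (constants at 40 °C)

the same everywhere: Q 0.40 M; D 0.700 equiv; time 3.0 h

| run | temperature |
|---|---|
| maple | 40 °C |
| alder | 55 °C |
| oak | 70 °C |

- the best flask by share of Q.D in all that became Q.D or G or Q2 or L; "all alike" if 1.5 percentage points covers them all (maple / alder / oak / all alike)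
- share of Q.D in all that became Q.D or G or Q2 or L, maple
- share of Q.D in all that became Q.D or G or Q2 or L, alder
- share of Q.D in all that became Q.D or G or Q2 or L, oak

- in percentages every species weighs as the Q in it: one Q2 counts as two
- two of one species on the left: rate k times its square, two consumed each time
- all constants are for 40 °C and move with temperature by the activation energies

**In the flasks.** You have Q leaving by several routes at once, and you want the route through D. At the start in maple that route takes 28.1% of the loss of Q. Heat tilts Q away from Q.D and toward G, because the barrier of Q → G stands 19.0 kJ mol⁻¹ above that of Q + D → Q.D.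

**Count what stays.** Don't count the Q.D made; count the fraction left. Let k be the constant of Q.D → L at the flask's temperature, and let t be a stretch of time. While no Q.D is being made, f = exp(−k t). In oak, k is 0.0129 min⁻¹, so over half the run the keep fraction, the part of the standing Q.D still there afterwards, is 31.2%. In oak, Q has a half-life by Q → G of 6.70 min, far shorter than the run, so there f should apply early.

**When you come.** In alder, k is 0.00218 min⁻¹, so over the full 3.0 h, f is 94.6% in maple, 67.5% in alder and 9.76% in oak. So I expect maple to lead, though I put no share on any flask. Don't stretch the time on oak, because the half-life of Q.D by Q.D → L is 0.896 h, shorter than the run.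

**The forecast.** It names maple, with 27.3%, 17.3% and 2.1% for maple, alder and oak, and says the decay to L “wipes out most of what forms at 70 °C while barely touching it at 40 °C”.

**The result.** The shares are 26.9% in maple, 17.3% in alder and 2.16% in oak, so maple is best. In oak at 1.50 h, Q stands at 0% and Q.D at 6.91%; the keep fraction makes that 2.16%, and the flask holds 2.16% at 3.00 h. In alder at 3.00 h, Q stands at 0.662% and Q.D at 17.1%; f to 30.0 h is 2.91%, which gives 0.498%, and the flask then holds 0.504%.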